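Two questions stood before me, the order in catalyst of the starting rate and the share of starting material left in the midnight run, and I reckoned both in fractions of the charge.

common to all: starting material 0.500 M
- summer: free catalyst 0.00100 M
- winter: free catalyst 5.00 × 10⁻⁴ M
- midnight: free catalyst 0.00100 M; time 520 min

| run | time / min | [starting material] / M |
|---|---|---|
| summer run | 17 | 0.345 |
| summer run | 34 | 0.264 |
| summer run | 52 | 0.216 |
| summer run | 69 | 0.197 |
| summer run | 86 | 0.188 |
| winter run | 17 | 0.482 |
| winter run | 34 | 0.464 |
| winter run | 52 | 0.450 |
| winter run | 69 | 0.443 |
| winter run | 86 | 0.430 |

(scatter of a reading: 0.005 M)

1. apparent order in [free catalyst] of the starting rate, round the charge of the summer run (the rate where two percent of its starting material have turned into product)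
2. starting material in the midnight run at 520 min, as a share of the starting material charged

- Overall: starting material -> product, with free catalyst as catalyst.
- Constant volume, constant temperature.
- An order is taken over about fifteen percent of the charge, up and down.

1. I compared the first interval of each run, using the logarithm of charge over reading to allow for starting material used up, and the winter run went at 0.0988 of the summer pace, a reading that carries the scatter of single points.

2. That pace, on half the catalyst, gave an average order of 3.34, which I took as my upper bound, while a catalyst working in simple proportion gave 1, my lower bound.

3. To tighten this I supposed a titration: a fixed amount of catalyst is lost at the outset and the rest works in proportion. The pace ratio then gave 0.555 as the working share, the part of the summer catalyst charge left to work, and the order at that charge is its inverse, 1.80, lower than the average.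

4. The midnight run has the summer charge, so I put its share below the last summer reading, 37.6 %. Summing a tail of later drops that shrank by the early ratio 0.593 gave an estimated lower bound of 35.0 %, and the latest ratio, 0.474, smaller than the early one, tightened my figure to 36.0 %.

5. The forecast, reasoning from “a titrating poison”, gave an order of 2.6 (1.7 to 3.7) and a share of 35.5 % (29 % to 38 %), both central values inside my brackets, though its order stood higher than my 1.80.

6. The simulation gave an order of 1.8 and a share of 36.3 %.

    free catalyst + starting material → product + free catalyst (43.38 M⁻¹ min⁻¹)
    free catalyst + product → spent catalyst + product (0.1260 M⁻¹ min⁻¹)
    free catalyst + impurity → spent catalyst

The order in the flask was 1.8, beside the 1.80 that my working share of 0.555 had given, and it stands there because the impurity takes free catalyst at once, its charge being 0.453 of the summer catalyst charge, where my reading of the two runs had put the loss at 0.445. In the run without that path the working share is 1, and its inverse is the order that run shows, 1.0.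

(The readings were generated by integration on assumed constants, and the scatter is random.)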